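**Plan**

1. Retrosynthesis: the exocyclic C7=CH2 bond is traced to a C7–CH2SiMe3 allylsilane and the C9 acetate to a C9 ketone; C3–Br and C3–CH3 are cut back to a C3 ketone; C4 is then excised (C3–C4 and C4–C5), C2–Cl is removed, and the remaining five-membered ring is opened at C1–C2 and C5–C6.
2. Enabling feature: ring B (C6, C1, C2 Cl, C3 Me/Br, C4, C5) without C4 is a 3-oxo cyclopentane spiro-fused at C6. A [3+2] cycloaddition onto a C6 exocyclic enone of ring A builds this ring in one step, and its C2 chlorine forces a one-carbon enlargement to take place on the C5 side.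
3. Forward order: ring A (C6–C11) is dimedone; the five-membered precursor of ring B is spiro-annulated at C6, oxidised to the C3 ketone, chlorinated at C2 and enlarged by insertion of C4; C3 then receives methyl and bromine; finally ring A is completed (C10 Br, C7 carbon, C9 carbinol, acetate, exocyclic alkene).
4. Stereochemistry: C6 from the chiral ligand of the cycloaddition; C2 by chlorination anti to the C11 gem-dimethyl group; C3 by anti opening of a chloronium ion by bromide; C10 by axial bromination of ring A in the conformer fixed by the axial C2 chlorine; C9 by oxazaborolidine-controlled reduction.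

Key step: step 6

Remark: atom labels C1–C11 are those of the target (ring A = C6–C11, ring B = C1–C6) and are used for every intermediate; the systematic names of the spiro[4.5] compounds 7–10 carry their own locants.
Remark: the CIP label of C6 changes along the route (R in 7–9, S in 10–18, R from 19 on) only because the ranking of its substituents changes; its geometry is set once in step 3.
Assumption: in step 3 the ligand L (phosphoramidite from 1,1′-bi-2-naphthol and trans-2,5-di(2-naphthyl)pyrrolidine) is used as the antipode that gives the 6R centre; the sense of induction cannot be predicted with confidence, and the mirror-image ligand is taken if it proves opposite.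
Assumption: in step 11 the CHBr–CMe2 flank of the C9 ketone is taken as the larger group in the oxazaborolidine model; if the opposite ranking holds, the S catalyst is used.

**Step 1**
Reactants: 1 dimedone
Product: 2 3-ethoxy-5,5-dimethylcyclohex-2-en-1-one
Conditions: EtOH, TsOH·H2O (cat.), toluene, reflux, azeotropic removal of water
Reagents that add atoms: ethanol, CCO
Why: Acid-catalysed enol etherification of a cyclic 1,3-diketone (vinylogous esterification) differentiates the two carbonyl groups of ring A as the C7 ketone and the C9 enol ether and leaves C6 as the only kinetically acidic position.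

**Step 2**
Reactants: 2 3-ethoxy-5,5-dimethylcyclohex-2-en-1-one
Product: 5 3-ethoxy-5,5-dimethyl-6-methylidenecyclohex-2-en-1-one, via Mannich base 3 (not isolated), via methiodide 4 (not isolated)
Conditions: LiN(iPr)2, THF, −78 °C; [Me2N=CH2]I, −78 °C to rt; MeI, CH2Cl2, rt; NaHCO3 (aq), CH2Cl2, rt
Reagents that add atoms: dimethylmethylideneammonium iodide, C=[N+](C)C.[I-]
Why: Kinetic α′-deprotonation at C6, Mannich reaction with the iminium salt and Hofmann-type elimination of the quaternised amine is the standard α-methylenation of a ketone and gives the cross-conjugated exocyclic enone, which is used at once.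

**Step 3**
Reactants: 5 3-ethoxy-5,5-dimethyl-6-methylidenecyclohex-2-en-1-one; 6 2-[(trimethylsilyl)methyl]allyl acetate
Product: 7 (5R)-8-ethoxy-10,10-dimethyl-2-methylidenespiro[4.5]dec-7-en-6-one
Conditions: Pd(dba)2 (5 mol %), ligand L (10 mol %), toluene, 23–45 °C
Reagents that add atoms: none
Why: Palladium–trimethylenemethane [3+2] cycloaddition: the zwitterionic π-allyl complex formed from 6 and zerovalent palladium adds through its carbanion to the exocyclic CH2 (C1–C2), and the resulting C6 enolate closes on the π-allyl terminus (C5–C6) on the face selected by the ligand, which sets the quaternary spiro centre C6.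

**Step 4**
Reactants: 7 (5R)-8-ethoxy-10,10-dimethyl-2-methylidenespiro[4.5]dec-7-en-6-one
Product: 8 (5R)-8-ethoxy-10,10-dimethylspiro[4.5]dec-7-ene-2,6-dione
Conditions: OsO4 (2 mol %), NaIO4, 2,6-lutidine, dioxane/H2O, rt
Reagents that add atoms: osmium tetroxide, O=[Os](=O)(=O)=O; sodium periodate, [Na+].[O-]I(=O)(=O)=O
Why: Lemieux–Johnson oxidation cleaves the isolated 1,1-disubstituted alkene far faster than the electron-poor push–pull C8=C9 bond and unveils the C3 ketone without touching C6.

**Step 5**
Reactants: 8 (5R)-8-ethoxy-10,10-dimethylspiro[4.5]dec-7-ene-2,6-dione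
Product: 10 (3S,5S)-3-chloro-8-ethoxy-10,10-dimethylspiro[4.5]dec-7-ene-2,6-dione, via silyl enol ether 9 (not isolated)
Conditions: LiN(SiMe3)2, Me3SiCl, THF, −78 °C; then N-chlorosuccinimide, THF, −78 to 0 °C
Reagents that add atoms: N-chlorosuccinimide, O=C1CCC(=O)N1Cl
Why: Kinetic enolisation of the 3,3-disubstituted cyclopentanone occurs at C2, away from the neopentyl C5 methylene, and α-chlorination of the trapped silyl enol ether takes place on the ring face opposite the C11 gem-dimethyl group (kinetic control), placing chlorine cis to C7; the centre is epimerisable and is carried on under non-equilibrating conditions.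

**Step 6**
Reactants: 10 (3S,5S)-3-chloro-8-ethoxy-10,10-dimethylspiro[4.5]dec-7-ene-2,6-dione; 11 trimethylsilyldiazomethane
Product: 13 (2S,6S)-2-chloro-9-ethoxy-11,11-dimethylspiro[5.5]undec-8-ene-3,7-dione, via silyl ketone 12 (not isolated)
Conditions: Me3SiCHN2 (1.2 equiv), BF3·OEt2 (2.2 equiv), CH2Cl2, −78 to −40 °C; NaHCO3 (aq); SiO2
Reagents that add atoms: none
Why: The diazo carbon adds to the BF3-activated C3 carbonyl of the α-chloro ketone, and the β-oxido diazonium ion loses N2 with a 1,2-shift of C5, so that the new carbon C4 is bonded to C3 and C5 and the α-silyl ketone 12 is C-desilylated on work-up. The closest known reaction type is the Lewis-acid-promoted diazoalkane homologation of cycloalkanones (Tiffeneau–Demjanov-type ring expansion), in which α-halo ketones expand away from the halogen-bearing carbon. No ring is closed: the existing five-membered ring is enlarged to ring B by one atom between C3 and C5, and no stereocentre is created because C4 ends as CH2 while C2 and C6 are not involved. The step needs migratory regioselectivity and carbonyl chemoselectivity: the electron-poor CHCl carbon C2 migrates poorly, so C5 moves, and the vinylogous ester carbonyl C7, hindered by the quaternary C6 and merely complexed by one equivalent of BF3, is far less electrophilic than the α-chloro ketone. A second insertion is held back by the silyl group flanking the new carbonyl until work-up and by the limited amount of diazoalkane, not by any lower reactivity of the six-membered ketone.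

**Step 7**
Reactants: 13 (2S,6S)-2-chloro-9-ethoxy-11,11-dimethylspiro[5.5]undec-8-ene-3,7-dione
Product: 14 (2S,3R,6S)-2-chloro-9-ethoxy-3-hydroxy-3,11,11-trimethylspiro[5.5]undec-8-en-7-one
Conditions: MeMgBr, CeCl3, THF, −78 °C
Reagents that add atoms: methylmagnesium bromide, C[Mg]Br
Why: 1,2-Addition of the weakly basic organocerium reagent to the α-chloro ketone outpaces enolisation and attack on the hindered vinylogous ester; methyl enters anti to the C2–Cl bond (polar Felkin–Anh control) to give mainly the cis chlorohydrin, and either C3 epimer is usable because this centre is reset in step 8.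

**Step 8**
Reactants: 14 (2S,3R,6S)-2-chloro-9-ethoxy-3-hydroxy-3,11,11-trimethylspiro[5.5]undec-8-en-7-one
Product: 15 (2S,3S,6S)-3-bromo-2-chloro-9-ethoxy-3,11,11-trimethylspiro[5.5]undec-8-en-7-one
Conditions: HBr (anhydrous, excess), CH2Cl2, −30 to 0 °C
Reagents that add atoms: hydrogen bromide, Br
Why: SN1 exchange of the tertiary carbinol: the C3 cation is bridged by the neighbouring chlorine (chloronium ion, the classical anchimeric pathway of chlorohydrins) and opened by bromide at the tertiary carbon anti to chlorine, which fixes C3 with bromine trans to chlorine and methyl equatorial, while any alkene formed by proton loss re-adds HBr in the Markovnikov sense through the same ion.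

**Step 9**
Reactants: 15 (2S,3S,6S)-3-bromo-2-chloro-9-ethoxy-3,11,11-trimethylspiro[5.5]undec-8-en-7-one
Product: 17 (2S,3S,6S,10R)-3,10-dibromo-2-chloro-9-ethoxy-3,11,11-trimethylspiro[5.5]undec-8-en-7-one, via silyl dienol ether 16 (not isolated)
Conditions: t-BuMe2SiOTf, Et3N, CH2Cl2, 0 °C; then N-bromosuccinimide (1.0 equiv), CH2Cl2, −78 °C
Reagents that add atoms: N-bromosuccinimide, O=C1CCC(=O)N1Br
Why: Soft γ-enolisation of the vinylogous ester (C6 is quaternary, so only C10–H can be removed) gives a 1-silyloxy-3-ethoxy diene that is brominated at its terminus C10 (vinylogous α-halogenation), and bromine is expected to enter axially, anti to the pseudoaxial C11 methyl group, in the ring A conformer whose C7–O bond is turned away from the axial C2 chlorine, which places it on the C1 side of ring A (10R).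

**Step 10**
Reactants: 17 (2S,3S,6S,10R)-3,10-dibromo-2-chloro-9-ethoxy-3,11,11-trimethylspiro[5.5]undec-8-en-7-one
Product: 19 (2S,3S,6R,10R)-3,10-dibromo-2-chloro-3,11,11-trimethyl-7-[(trimethylsilyl)methyl]spiro[5.5]undec-7-en-9-one, via tertiary carbinol 18 (not isolated)
Conditions: Me3SiCH2Li, CeCl3, THF, −78 to −40 °C; then 1 M HCl, THF, 0 °C
Reagents that add atoms: (trimethylsilyl)methyllithium, [Li]C[Si](C)(C)C
Why: Stork–Danheiser transposition: the organocerium reagent adds 1,2 to the hindered C7 carbonyl and dilute acid converts the 3-ethoxy allylic carbinol into the transposed enone with the ketone at C9, so that the future methylene carbon sits on C7 as an allylsilane; this avoids the 1-ethoxy diene that direct methylenation would give, which hydrolyses by protonation at the exocyclic terminus to the conjugated C7-methyl enone.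

**Step 11**
Reactants: 19 (2S,3S,6R,10R)-3,10-dibromo-2-chloro-3,11,11-trimethyl-7-[(trimethylsilyl)methyl]spiro[5.5]undec-7-en-9-one
Product: 20 (2S,3S,6R,9S,10R)-3,10-dibromo-2-chloro-3,11,11-trimethyl-7-[(trimethylsilyl)methyl]spiro[5.5]undec-7-en-9-ol
Conditions: (R)-1-methyl-3,3-diphenyltetrahydro-1H,3H-pyrrolo[1,2-c][1,3,2]oxazaborole (0.5 equiv), catecholborane, toluene, −78 °C; pH 7 buffer
Reagents that add atoms: none
Why: Corey–Bakshi–Shibata reduction: the oxazaborolidine binds the C9 carbonyl on the side of the vinylic C8–H, away from the larger CHBr–CMe2 flank, and delivers hydride from catecholborane to the face anti to the C10–Br bond, giving the 9S carbinol cis to bromine without 1,4-reduction or hydroboration of the allylsilane.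

**Step 12**
Reactants: 20 (2S,3S,6R,9S,10R)-3,10-dibromo-2-chloro-3,11,11-trimethyl-7-[(trimethylsilyl)methyl]spiro[5.5]undec-7-en-9-ol
Product: 21 (2S,3S,6R,9S,10R)-3,10-dibromo-2-chloro-3,11,11-trimethyl-7-[(trimethylsilyl)methyl]spiro[5.5]undec-7-en-9-yl acetate
Conditions: Ac2O, pyridine, DMAP (cat.), CH2Cl2, 0 °C to rt
Reagents that add atoms: acetic anhydride, CC(=O)OC(C)=O
Why: Nucleophile-catalysed O-acylation of the secondary allylic alcohol proceeds with retention at C9, the cis bromohydrin cannot close to an epoxide under the mild base, and the acetate disfavours ionisation at C9 in the last step.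

**Step 13**
Reactants: 21 (2S,3S,6R,9S,10R)-3,10-dibromo-2-chloro-3,11,11-trimethyl-7-[(trimethylsilyl)methyl]spiro[5.5]undec-7-en-9-yl acetate
Product: 22 9-acetylisoobtusol
Conditions: CF3CO2H (2–3 equiv), CH2Cl2, −20 to 0 °C, short reaction time; NaHCO3 (aq)
Reagents that add atoms: none
Why: Protodesilylation of the allylsilane with allylic transposition (SE2′): the proton adds to C8, the tertiary C7 cation is stabilised by the β-silicon and loses the silyl group, which moves the double bond regiospecifically into the exocyclic C7=CH2 position without creating or disturbing a stereocentre, the allylsilane being far more nucleophilic than the product alkene.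

**Compound list**

1 | dimedone (5,5-dimethylcyclohexane-1,3-dione) | CC1(C)CC(=O)CC(=O)C1 | starting material
2 | 3-ethoxy-5,5-dimethylcyclohex-2-en-1-one | CCOC1=CC(=O)CC(C)(C)C1 | intermediate
3 | 6-[(dimethylamino)methyl]-3-ethoxy-5,5-dimethylcyclohex-2-en-1-one (racemic Mannich base) | CCOC1=CC(=O)C(CN(C)C)C(C)(C)C1 | intermediate
4 | [(4-ethoxy-6,6-dimethyl-2-oxocyclohex-3-en-1-yl)methyl]trimethylammonium iodide (racemic) | CCOC1=CC(=O)C(C[N+](C)(C)C)C(C)(C)C1.[I-] | intermediate
5 | 3-ethoxy-5,5-dimethyl-6-methylidenecyclohex-2-en-1-one | CCOC1=CC(=O)C(=C)C(C)(C)C1 | intermediate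
6 | 2-[(trimethylsilyl)methyl]allyl acetate | CC(=O)OCC(=C)C[Si](C)(C)C | starting material
7 | (5R)-8-ethoxy-10,10-dimethyl-2-methylidenespiro[4.5]dec-7-en-6-one | O=C1C=C(OCC)CC(C)(C)[C@@]12CC(=C)CC2 | intermediate
8 | (5R)-8-ethoxy-10,10-dimethylspiro[4.5]dec-7-ene-2,6-dione | O=C1C=C(OCC)CC(C)(C)[C@@]12CC(=O)CC2 | intermediate
9 | (5R)-8-ethoxy-10,10-dimethyl-2-[(trimethylsilyl)oxy]spiro[4.5]deca-2,7-dien-6-one | O=C1C=C(OCC)CC(C)(C)[C@@]12CC(O[Si](C)(C)C)=CC2 | intermediate
10 | (3S,5S)-3-chloro-8-ethoxy-10,10-dimethylspiro[4.5]dec-7-ene-2,6-dione (Cl cis to the C7 carbonyl) | O=C1C=C(OCC)CC(C)(C)[C@@]12CC(=O)[C@@H](Cl)C2 | intermediate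
11 | trimethylsilyldiazomethane | C[Si](C)(C)C=[N+]=[N-] | starting material
12 | (2S,6S)-2-chloro-9-ethoxy-11,11-dimethyl-4-(trimethylsilyl)spiro[5.5]undec-8-ene-3,7-dione (C4 epimers) | O=C1C=C(OCC)CC(C)(C)[C@@]12CC([Si](C)(C)C)C(=O)[C@@H](Cl)C2 | intermediate
13 | (2S,6S)-2-chloro-9-ethoxy-11,11-dimethylspiro[5.5]undec-8-ene-3,7-dione | O=C1C=C(OCC)CC(C)(C)[C@@]12CCC(=O)[C@@H](Cl)C2 | intermediate
14 | (2S,3R,6S)-2-chloro-9-ethoxy-3-hydroxy-3,11,11-trimethylspiro[5.5]undec-8-en-7-one (OH cis to Cl) | O=C1C=C(OCC)CC(C)(C)[C@@]12CC[C@@](C)(O)[C@@H](Cl)C2 | intermediate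
15 | (2S,3S,6S)-3-bromo-2-chloro-9-ethoxy-3,11,11-trimethylspiro[5.5]undec-8-en-7-one (Br trans to Cl) | O=C1C=C(OCC)CC(C)(C)[C@@]12CC[C@](C)(Br)[C@@H](Cl)C2 | intermediate
16 | (2S,3S,6S)-3-bromo-7-[(tert-butyldimethylsilyl)oxy]-2-chloro-9-ethoxy-3,11,11-trimethylspiro[5.5]undeca-7,9-diene | CC(C)(C)[Si](C)(C)OC1=CC(OCC)=CC(C)(C)[C@@]12CC[C@](C)(Br)[C@@H](Cl)C2 | intermediate
17 | (2S,3S,6S,10R)-3,10-dibromo-2-chloro-9-ethoxy-3,11,11-trimethylspiro[5.5]undec-8-en-7-one | O=C1C=C(OCC)[C@H](Br)C(C)(C)[C@@]12CC[C@](C)(Br)[C@@H](Cl)C2 | intermediate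
18 | (2S,3S,6S,10R)-3,10-dibromo-2-chloro-9-ethoxy-3,11,11-trimethyl-7-[(trimethylsilyl)methyl]spiro[5.5]undec-8-en-7-ol (C7 epimers) | C[Si](C)(C)CC1(O)C=C(OCC)[C@H](Br)C(C)(C)[C@@]12CC[C@](C)(Br)[C@@H](Cl)C2 | intermediate
19 | (2S,3S,6R,10R)-3,10-dibromo-2-chloro-3,11,11-trimethyl-7-[(trimethylsilyl)methyl]spiro[5.5]undec-7-en-9-one | C[Si](C)(C)CC1=CC(=O)[C@H](Br)C(C)(C)[C@@]12CC[C@](C)(Br)[C@@H](Cl)C2 | intermediate
20 | (2S,3S,6R,9S,10R)-3,10-dibromo-2-chloro-3,11,11-trimethyl-7-[(trimethylsilyl)methyl]spiro[5.5]undec-7-en-9-ol (OH cis to the C10 Br) | C[Si](C)(C)CC1=C[C@H](O)[C@H](Br)C(C)(C)[C@@]12CC[C@](C)(Br)[C@@H](Cl)C2 | intermediate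
21 | (2S,3S,6R,9S,10R)-3,10-dibromo-2-chloro-3,11,11-trimethyl-7-[(trimethylsilyl)methyl]spiro[5.5]undec-7-en-9-yl acetate | C[Si](C)(C)CC1=C[C@H](OC(C)=O)[C@H](Br)C(C)(C)[C@@]12CC[C@](C)(Br)[C@@H](Cl)C2 | intermediate
22 | 9-acetylisoobtusol, (2S,3S,6R,9S,10R)-3,10-dibromo-2-chloro-3,11,11-trimethyl-7-methylidenespiro[5.5]undecan-9-yl acetate | C=C1C[C@H](OC(C)=O)[C@H](Br)C(C)(C)[C@@]12CC[C@](C)(Br)[C@@H](Cl)C2 | target

**Step count and risks**

Total: 13 steps. Longest linear sequence: 13 steps (1 to 22); compounds 6 and 11 are purchased.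

Most likely to fail:

**Step 3.** The unsubstituted trimethylenemethane complex may add only sluggishly to the hindered, electron-rich cross-conjugated enone, so that donor oligomerisation and dimerisation of 5 take over. The ring-closing enolate alkylation, which alone creates the stereocentre next to the gem-dimethyl carbon, may also discriminate its two faces poorly.
Fallback: the quaternary centre is set by palladium-catalysed decarboxylative asymmetric allylic alkylation and the five-membered ring is closed by metathesis; the sequence sets out from 2 and returns at 8.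
- Compound 2 is alkylated at C6 (LiN(iPr)2, THF, −78 °C; 2-methoxyallyl bromide) to 3-ethoxy-6-(2-methoxyprop-2-en-1-yl)-5,5-dimethylcyclohex-2-en-1-one F1.
- Its lithium enolate is O-acylated with allyl chloroformate to the allyl enol carbonate, allyl 3-ethoxy-6-(2-methoxyprop-2-en-1-yl)-5,5-dimethylcyclohexa-1,3-dien-1-yl carbonate F2.
- Pd2(dba)3 with the appropriate enantiomer of a tert-butyl phosphinooxazoline ligand in toluene then gives, with loss of CO2, (6R)-3-ethoxy-6-(2-methoxyprop-2-en-1-yl)-5,5-dimethyl-6-(prop-2-en-1-yl)cyclohex-2-en-1-one F3.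
- Ring-closing metathesis of the allyl and 2-methoxyallyl arms with the second-generation Grubbs catalyst forms the cyclic enol ether (5R)-8-ethoxy-2-methoxy-10,10-dimethylspiro[4.5]deca-2,7-dien-6-one F4.
- Oxalic acid in wet CH2Cl2 hydrolyses the simple enol ether, much faster than the vinylogous ester, to ketone 8.

**Step 9.** The facial selectivity of the C10 bromination rests on a remote conformational bias (C1 side against C5 side of ring A, transmitted only through the axial C2 chlorine); it may be low, or the halogen may enter mainly from the wrong face.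
Fallback: the order in which bromine and hydrogen are placed on C10 is reversed, so that the same facial preference now delivers the desired epimer; the sequence sets out from 15 and returns at 17.
- Bromination as in step 9 is accepted to give the epimer (2S,3S,6S,10S)-3,10-dibromo-2-chloro-9-ethoxy-3,11,11-trimethylspiro[5.5]undec-8-en-7-one F5.
- This is enolised again (t-BuMe2SiOTf, Et3N, CH2Cl2, 0 °C) to the C10-brominated diene (2S,3S,6S)-3,10-dibromo-7-[(tert-butyldimethylsilyl)oxy]-2-chloro-9-ethoxy-3,11,11-trimethylspiro[5.5]undeca-7,9-diene F6.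
- Kinetic protonation at C10 (CF3CO2H, 1 equiv, CH2Cl2, −78 °C) brings hydrogen in from the face the electrophile prefers and leaves bromine on the C1 side, giving 17.
- The same two operations recycle any minor epimer separated by chromatography.

**Step 6.** The Lewis acid may be drained by the vinylogous ester, the tetrahedral diazonium alkoxide may close to the spiro epoxide instead of rearranging, the chlorinated carbon may migrate in part, and the ring-enlarged ketone may take up a second carbon.
Fallback: an acceptor-substituted diazo compound is used, whose β-keto ester product is enolised and resists further insertion; the sequence sets out from 10 and returns at 13.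
- tert-Butyl diazoacetate with BF3·OEt2 in CH2Cl2 (−78 to 0 °C) gives tert-butyl (2S,6S)-2-chloro-9-ethoxy-11,11-dimethyl-3,7-dioxospiro[5.5]undec-8-ene-4-carboxylate F7.
- CF3CO2H in CH2Cl2 at rt cleaves the tert-butyl ester to (2S,6S)-2-chloro-9-ethoxy-11,11-dimethyl-3,7-dioxospiro[5.5]undec-8-ene-4-carboxylic acid F8.
- F8 loses CO2 on gentle warming in toluene to give 13.

**Further compounds**

F1 | step 3 | 3-ethoxy-6-(2-methoxyprop-2-en-1-yl)-5,5-dimethylcyclohex-2-en-1-one (racemic) | CCOC1=CC(=O)C(CC(OC)=C)C(C)(C)C1
F2 | step 3 | allyl 3-ethoxy-6-(2-methoxyprop-2-en-1-yl)-5,5-dimethylcyclohexa-1,3-dien-1-yl carbonate | C=CCOC(=O)OC1=C(CC(OC)=C)C(C)(C)CC(OCC)=C1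
F3 | step 3 | (6R)-3-ethoxy-6-(2-methoxyprop-2-en-1-yl)-5,5-dimethyl-6-(prop-2-en-1-yl)cyclohex-2-en-1-one | O=C1C=C(OCC)CC(C)(C)[C@@]1(CC=C)CC(OC)=C
F4 | step 3 | (5R)-8-ethoxy-2-methoxy-10,10-dimethylspiro[4.5]deca-2,7-dien-6-one | O=C1C=C(OCC)CC(C)(C)[C@@]12CC(OC)=CC2
F5 | step 9 | (2S,3S,6S,10S)-3,10-dibromo-2-chloro-9-ethoxy-3,11,11-trimethylspiro[5.5]undec-8-en-7-one | O=C1C=C(OCC)[C@@H](Br)C(C)(C)[C@@]12CC[C@](C)(Br)[C@@H](Cl)C2
F6 | step 9 | (2S,3S,6S)-3,10-dibromo-7-[(tert-butyldimethylsilyl)oxy]-2-chloro-9-ethoxy-3,11,11-trimethylspiro[5.5]undeca-7,9-diene | CC(C)(C)[Si](C)(C)OC1=CC(OCC)=C(Br)C(C)(C)[C@@]12CC[C@](C)(Br)[C@@H](Cl)C2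
F7 | step 6 | tert-butyl (2S,6S)-2-chloro-9-ethoxy-11,11-dimethyl-3,7-dioxospiro[5.5]undec-8-ene-4-carboxylate (C4 epimers) | O=C1C=C(OCC)CC(C)(C)[C@@]12CC(C(=O)OC(C)(C)C)C(=O)[C@@H](Cl)C2
F8 | step 6 | (2S,6S)-2-chloro-9-ethoxy-11,11-dimethyl-3,7-dioxospiro[5.5]undec-8-ene-4-carboxylic acid (C4 epimers) | O=C1C=C(OCC)CC(C)(C)[C@@]12CC(C(=O)O)C(=O)[C@@H](Cl)C2
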